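The earlier runs and the new flask were computed on assumed constants, noise included.

The target in the noon flask read 23.6% at 6.00 h, then 22.9% and 26.2%, a last step of 3.3 percentage points against a scatter of 1 point, and the solid substrate read 0% at 3.00 h. I took this as a plateau, the dissolved isomers at their end state (thermodynamic control), and I had to choose the next move.

| flask | solid substrate | temperature | remark | time |
|---|---|---|---|---|
| noon | 1.2 M | 25 °C | the very flask that is asked about, followed so far |  |
| flask | 1.2 M | 25 °C |  | 20 h |

- noon (time / h: target / %, solid substrate / %): 1.50: 10.2, 19.3; 3.00: 18.1, 0; 6.00: 23.6, 0; 10.0: 22.9, 0; 20.0: 26.2, 0.9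

(standard deviation of a reading: 1 percentage point)

- solid substrate is a solid; its amount is given per volume of the solution
- removed target is counted in
- the numbers in the tables scatter by 1 percentage point (one standard deviation)
- steps that have been proposed: isomer of the product A <-> isomer of the product B; isomer of the product B <-> starting material; solid substrate <-> starting material; starting material <-> target; target <-> isomer of the product A; target <-> isomer of the product C
- at the start none of the solid substrate is in solution

- Wednesday's: at 20 h raise the temperature by 25 K, then wait 40 h
- Tuesday's: at 20 h take out 90% of the target then present, then wait 40 h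
- Sunday's: change nothing and wait 40 h more

* target, in percent of the solid substrate first charged, at 20 h
* what to do for the largest gain in target; "none" if nothing gains more than 2 percentage points (Wednesday's / Tuesday's / Sunday's / none)
* target present, with what was taken out counted in, in percent of the solid substrate first charged, after Wednesday's
* target present, with what was taken out counted in, in percent of the solid substrate first charged, after Tuesday's

I averaged the three plateau readings:

f = 24.2%

This f, the plateau share, is the target's fraction of the charge once the readings stop moving. It was also my answer for now. I reckoned Sunday's to leave f where it stood and so to gain nothing. Tuesday's removes x·f, with x = 90%, and I assumed the remaining pool returns to the same share, so that G, the target after Tuesday's with what was taken out counted in, is: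

G = x·f + f·(1 − x·f) = 40.8%

That is a gain of 17 points. Wednesday's changes f itself, and readings at one temperature do not show how f moves with heat. So my test was this: heating wins if the heated share exceeds G. With no reading to suggest that, I chose Tuesday's.

The forecast also chose Tuesday's, with now at 25% (23.3% to 26.5%), g1 at 25% (17% to 33%) and g2 at 41% (33% to 45%). On heating it said: “Isomers usually move modestly and the sign is unknown”.

The flask gave now = 24.5%, g1 = 68.6%, g2 = 41.1% and best = Wednesday's, with gains of 44 points for Wednesday's, 17 points for Tuesday's and 0 points for Sunday's.

    isomer of the product A ⇌ isomer of the product B (K = 4.20, k = 8.40 × 10⁻⁵ s⁻¹, Ea = 89.0 kJ mol⁻¹, ΔH = −43.0 kJ mol⁻¹)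
    isomer of the product B ⇌ starting material (k = 2.00 × 10⁻⁴ s⁻¹, Ea = 98.0 kJ mol⁻¹)
    solid substrate ⇌ starting material, rate k3*(cs3 - [starting material]) while solid is left; crystals form when [starting material] > cs3 (solubility = 0.760 M, k = 3.70 × 10⁻⁴ s⁻¹)
    starting material ⇌ target (K = 1.20, k = 1.30 × 10⁻⁴ s⁻¹, Ea = 90.0 kJ mol⁻¹, ΔH = 46.0 kJ mol⁻¹)
    target ⇌ isomer of the product A (K = 0.360, k = 5.10 × 10⁻⁵ s⁻¹, Ea = 93.0 kJ mol⁻¹, ΔH = −51.0 kJ mol⁻¹)
    target ⇌ isomer of the product C (K = 0.380, k = 3.70 × 10⁻⁴ s⁻¹, Ea = 92.0 kJ mol⁻¹, ΔH = −41.0 kJ mol⁻¹)
    (constants at 25 °C)

My G of 40.8% stood beside 41.1%, but heating took the share from my 24.2% to 68.6%, above G, so my choice failed the test. For the flask kept at 40 °C, I carried each equilibrium constant from T_ref = 25 °C to that temperature T by exp[−ΔH/R·(1/T − 1/T_ref)], ΔH being the enthalpy of the step. Here a is target over starting material, b isomer of the product A over target, c isomer of the product C over target, and d isomer of the product B over isomer of the product A: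

a = 2.92, b = 0.134, c = 0.172, d = 1.83

f = 1/(1 + 1/a + b + c + b·d) = 52.8%

That flask held 52.8% of target at 20.0 h.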